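**Retrosynthetic overview**

1. Target ⇒ 8-alkynyl tetra-O-benzyl isoflavone. The C5 side chain comes from 2-methylbut-3-yn-2-ol by Sonogashira coupling to an 8-iodoisoflavone, and one hydrogenation saturates the alkyne and removes all benzyl groups.
2. Ring C (the pyranone, the only ring built) ⇒ 2'-hydroxychalcone, by oxidative 1,2-aryl shift with Tl(NO3)3 to a β-keto acetal and acid ring closure through the single free phenol, which fixes iodine at C8.
3. Key C–C bond: chalcone ⇒ ring A acetophenone + ring B aldehyde by an intermolecular Claisen–Schmidt aldol condensation.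
4. Ring A fragment ⇒ 2',4',6'-trihydroxyacetophenone (di-O-benzylation, iodination ortho to the free OH); ring B fragment ⇒ 2,4-dihydroxybenzaldehyde (di-O-benzylation).
5. Ring order: rings A and B are bought as benzenoid starting materials; ring C is closed last among the rings, in step 6.

Assumption: the target has no stereocentre and no stereogenic double bond, so the achiral compound as drawn is the "single enantiomer"; commercial 2',4',6'-trihydroxyacetophenone monohydrate is dried before use.

**Route**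

Step 1

Reactants: 1 1-(2,4,6-trihydroxyphenyl)ethan-1-one

Product: 2 1-[2,4-bis(benzyloxy)-6-hydroxyphenyl]ethan-1-one

Conditions: BnBr (2.05 equiv), K2CO3 (2.2 equiv), DMF, 0 °C → rt, 16 h

Reagents that add atoms: benzyl bromide, `BrCc1ccccc1`

Why: Williamson etherification in which the para-OH and one of the two equivalent ortho-OH groups are benzylated, while the remaining ortho-OH is held in a hydrogen bond to the acetyl carbonyl and stays free.

Step 2

Reactants: 2 1-[2,4-bis(benzyloxy)-6-hydroxyphenyl]ethan-1-one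

Product: 3 1-[4,6-bis(benzyloxy)-2-hydroxy-3-iodophenyl]ethan-1-one

Conditions: BnNMe3·ICl2 (1.05 equiv), NaHCO3 (3 equiv), CH2Cl2/MeOH (5:2), rt, 3 h

Reagents that add atoms: benzyltrimethylammonium dichloroiodate, `C[N+](C)(C)Cc1ccccc1.Cl[I-]Cl`

Why: Electrophilic aromatic iodination in which the free chelated phenol directs iodine to its own ortho position C3 rather than to the more crowded C5 between the two benzyloxy groups, placing iodine next to the oxygen that later becomes O1 (regiochemistry confirmed by HMBC from the chelated OH proton).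

Step 3

Reactants: 4 2,4-dihydroxybenzaldehyde

Product: 5 2,4-bis(benzyloxy)benzaldehyde

Conditions: BnBr (2.3 equiv), K2CO3 (3 equiv), DMF, 60 °C, 4 h

Reagents that add atoms: benzyl bromide, `BrCc1ccccc1`

Why: Williamson etherification of both phenols under standard carbonate conditions, with mild heating to alkylate the chelated 2-OH.

Step 4

Reactants: 3 1-[4,6-bis(benzyloxy)-2-hydroxy-3-iodophenyl]ethan-1-one; 5 2,4-bis(benzyloxy)benzaldehyde

Product: 7 (E)-1-[4,6-bis(benzyloxy)-2-hydroxy-3-iodophenyl]-3-[2,4-bis(benzyloxy)phenyl]prop-2-en-1-one, via racemic β-hydroxy ketone aldol adduct 6 (not isolated)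

Conditions: KOH (50% aq., 10 equiv), EtOH/THF (1:1), rt, 48 h; then cold 1 M HCl

Reagents that add atoms: none

Why: Claisen–Schmidt aldol condensation in which the acetophenone enolate adds to the non-enolisable aldehyde and the aldol adduct loses water by E1cB elimination to give the thermodynamically favoured (E)-enone, so no stereocentre survives.

Step 5

Reactants: 7 (E)-1-[4,6-bis(benzyloxy)-2-hydroxy-3-iodophenyl]-3-[2,4-bis(benzyloxy)phenyl]prop-2-en-1-one

Product: 8 1-[4,6-bis(benzyloxy)-2-hydroxy-3-iodophenyl]-2-[2,4-bis(benzyloxy)phenyl]-3,3-dimethoxypropan-1-one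

Conditions: Tl(NO3)3·3H2O (1.2 equiv), MeOH/HC(OMe)3/CH2Cl2 (3:1:1), rt, 16 h; filter off TlNO3, NaHCO3 wash

Reagents that add atoms: methanol, `CO`

Why: Oxidative rearrangement of a chalcone by trivalent thallium, in which methoxythallation of the enone is followed by a 1,2-shift of the electron-rich 2,4-bis(benzyloxy)phenyl ring from the β- to the α-carbon with loss of monovalent thallium and trapping of the oxocarbenium ion by methanol (the new stereocentre is racemic and is destroyed in step 6).

Step 6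

Reactants: 8 1-[4,6-bis(benzyloxy)-2-hydroxy-3-iodophenyl]-2-[2,4-bis(benzyloxy)phenyl]-3,3-dimethoxypropan-1-one

Product: 9 5,7-bis(benzyloxy)-3-[2,4-bis(benzyloxy)phenyl]-8-iodo-4H-chromen-4-one

Conditions: 10% aq. HCl (cat.), MeOH/THF (1:1), reflux, 3 h

Reagents that add atoms: none

Why: Acid-catalysed cyclodehydration (acetal exchange, then elimination of methanol) in which the only free phenol, the one next to iodine, attacks the acetal carbon, so ring C closes in one sense only, iodine ends up at C8 and the benzyl ethers survive the dilute acid.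

Step 7

Reactants: 9 5,7-bis(benzyloxy)-3-[2,4-bis(benzyloxy)phenyl]-8-iodo-4H-chromen-4-one; 10 2-methylbut-3-yn-2-ol

Product: 11 5,7-bis(benzyloxy)-3-[2,4-bis(benzyloxy)phenyl]-8-(3-hydroxy-3-methylbut-1-yn-1-yl)-4H-chromen-4-one

Conditions: PdCl2(PPh3)2 (5 mol %), CuI (10 mol %), Et3N (5 equiv), 10 (3 equiv), DMF, 70 °C, Ar, 6 h

Reagents that add atoms: none

Why: Sonogashira coupling (oxidative addition of zerovalent palladium into the C8–I bond, transmetalation from the copper acetylide, reductive elimination), in which no free hydroxyl sits ortho to the new alkyne, so no furan can close, and the non-nucleophilic tertiary amine leaves the chromone ring intact.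

Step 8

Reactants: 11 5,7-bis(benzyloxy)-3-[2,4-bis(benzyloxy)phenyl]-8-(3-hydroxy-3-methylbut-1-yn-1-yl)-4H-chromen-4-one

Product: 12 3-(2,4-dihydroxyphenyl)-5,7-dihydroxy-8-(3-hydroxy-3-methylbutyl)-4H-chromen-4-one

Conditions: H2 (1 atm), 10% Pd/C, EtOAc/MeOH (1:1), rt, 2–4 h, stopped at full debenzylation (LC–MS)

Reagents that add atoms: none

Why: Catalytic hydrogenation with concurrent hydrogenolysis, in which the alkyne is saturated and the four benzyl ethers are cleaved to toluene faster than the vinylogous-ester C2=C3 bond is reduced, while the neutral medium keeps the tertiary alcohol from dehydrating or cyclising onto the 7-OH; the product is achiral.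

**Compound list**

```
1 | 1-(2,4,6-trihydroxyphenyl)ethan-1-one (2',4',6'-trihydroxyacetophenone) | CC(=O)c1c(O)cc(O)cc1O | starting material
2 | 1-[2,4-bis(benzyloxy)-6-hydroxyphenyl]ethan-1-one | CC(=O)c1c(O)cc(OCc2ccccc2)cc1OCc1ccccc1 | intermediate
3 | 1-[4,6-bis(benzyloxy)-2-hydroxy-3-iodophenyl]ethan-1-one | CC(=O)c1c(O)c(I)c(OCc2ccccc2)cc1OCc1ccccc1 | intermediate
4 | 2,4-dihydroxybenzaldehyde | O=Cc1ccc(O)cc1O | starting material
5 | 2,4-bis(benzyloxy)benzaldehyde | O=Cc1ccc(OCc2ccccc2)cc1OCc1ccccc1 | intermediate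
6 | 1-[4,6-bis(benzyloxy)-2-hydroxy-3-iodophenyl]-3-[2,4-bis(benzyloxy)phenyl]-3-hydroxypropan-1-one (racemic aldol adduct, not isolated) | O=C(CC(O)c1ccc(OCc2ccccc2)cc1OCc1ccccc1)c1c(O)c(I)c(OCc2ccccc2)cc1OCc1ccccc1 | intermediate
7 | (E)-1-[4,6-bis(benzyloxy)-2-hydroxy-3-iodophenyl]-3-[2,4-bis(benzyloxy)phenyl]prop-2-en-1-one | O=C(/C=C/c1ccc(OCc2ccccc2)cc1OCc1ccccc1)c1c(O)c(I)c(OCc2ccccc2)cc1OCc1ccccc1 | intermediate
8 | 1-[4,6-bis(benzyloxy)-2-hydroxy-3-iodophenyl]-2-[2,4-bis(benzyloxy)phenyl]-3,3-dimethoxypropan-1-one (racemic) | COC(OC)C(C(=O)c1c(O)c(I)c(OCc2ccccc2)cc1OCc1ccccc1)c1ccc(OCc2ccccc2)cc1OCc1ccccc1 | intermediate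
9 | 5,7-bis(benzyloxy)-3-[2,4-bis(benzyloxy)phenyl]-8-iodo-4H-chromen-4-one | Ic1c(OCc2ccccc2)cc(OCc2ccccc2)c2c(=O)c(-c3ccc(OCc4ccccc4)cc3OCc3ccccc3)coc12 | intermediate
10 | 2-methylbut-3-yn-2-ol | CC(C)(O)C#C | starting material
11 | 5,7-bis(benzyloxy)-3-[2,4-bis(benzyloxy)phenyl]-8-(3-hydroxy-3-methylbut-1-yn-1-yl)-4H-chromen-4-one | CC(C)(O)C#Cc1c(OCc2ccccc2)cc(OCc2ccccc2)c2c(=O)c(-c3ccc(OCc4ccccc4)cc3OCc3ccccc3)coc12 | intermediate
12 | 3-(2,4-dihydroxyphenyl)-5,7-dihydroxy-8-(3-hydroxy-3-methylbutyl)-4H-chromen-4-one (2,3-dehydrokievitone hydrate, achiral) | CC(C)(O)CCc1c(O)cc(O)c2c(=O)c(-c3ccc(O)cc3O)coc12 | target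
```

**Totals**

Total step count: 8. Longest linear sequence: 7 steps (steps 1, 2, 4, 5, 6, 7, 8 from compound 1; step 3 is the convergent branch).

**Three steps most likely to fail, each with a fallback**

Step 5 (oxidative aryl shift with Tl(NO3)3). The risks are aurone formation, over-oxidation of the electron-rich rings and the handling of toxic thallium salts. The fallback sets out from 7 and comes back at 9, bypassing 8 and step 6, by the epoxide and acyl-shift route instead of a metal-mediated aryl shift. The chelated 2'-OH of 7 is capped with MOMCl (NaH, DMF, 0 °C) to give the 2'-O-methoxymethyl chalcone F1. Nucleophilic epoxidation (30% H2O2, aq. NaOH, MeOH/THF, 0 °C to rt) gives the racemic trans-epoxy ketone F2. BF3·OEt2 (CH2Cl2, 0 °C) ionises the benzylic C–O bond and triggers a 1,2-aroyl shift to the α-formyl deoxybenzoin F3. Heating F3 in 10% HCl/MeOH removes the MOM group and cyclodehydrates directly to 9.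

Step 7 (Sonogashira coupling at the hindered, electron-rich C8 iodide). The risks are slow oxidative addition and copper-mediated homocoupling of the alkynol. The fallback sets out from 9 and comes back at 12 without passing through 11. A copper-free Heck reaction of 9 with 2-methylbut-3-en-2-ol (Pd(OAc)2, Bu4NCl, NaHCO3, DMF, 90 °C) gives the (E)-styrenyl tertiary alcohol F4. The H2, Pd/C treatment of step 8 then saturates the alkene and removes the four benzyl groups to give 12.

Step 8 (global hydrogenation). The risk is partial reduction of the C2=C3 bond to the isoflavanone before debenzylation is complete. The fallback sets out from 11 and comes back at 12 by reducing fully and then re-oxidising. Hydrogenation of 11 is driven to completion (H2, 10% Pd/C, acetone, prolonged) to give racemic kievitone hydrate F5. The four phenols are acetylated (Ac2O, pyridine, rt, no DMAP, so the tertiary alcohol is untouched) to give the isoflavanone tetraacetate F6. DDQ (dioxane, reflux) dehydrogenates C2–C3 to the isoflavone tetraacetate F7. Mild methanolysis (K2CO3, MeOH, 0 °C to rt, then dilute acid work-up) removes the acetates to give 12.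

**Further compounds**

```
F1 | step 5 | (E)-1-[4,6-bis(benzyloxy)-3-iodo-2-(methoxymethoxy)phenyl]-3-[2,4-bis(benzyloxy)phenyl]prop-2-en-1-one | COCOc1c(I)c(OCc2ccccc2)cc(OCc2ccccc2)c1C(=O)/C=C/c1ccc(OCc2ccccc2)cc1OCc1ccccc1
F2 | step 5 | racemic trans-[4,6-bis(benzyloxy)-3-iodo-2-(methoxymethoxy)phenyl]{3-[2,4-bis(benzyloxy)phenyl]oxiran-2-yl}methanone (one enantiomer drawn) | COCOc1c(I)c(OCc2ccccc2)cc(OCc2ccccc2)c1C(=O)[C@@H]1O[C@H]1c1ccc(OCc2ccccc2)cc1OCc1ccccc1
F3 | step 5 | 2-[2,4-bis(benzyloxy)phenyl]-3-[4,6-bis(benzyloxy)-3-iodo-2-(methoxymethoxy)phenyl]-3-oxopropanal (racemic, enolisable) | O=CC(c1ccc(OCc2ccccc2)cc1OCc1ccccc1)C(=O)c1c(OCOC)c(I)c(OCc2ccccc2)cc1OCc1ccccc1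
F4 | step 7 | 5,7-bis(benzyloxy)-3-[2,4-bis(benzyloxy)phenyl]-8-[(E)-3-hydroxy-3-methylbut-1-en-1-yl]-4H-chromen-4-one | CC(C)(O)/C=C/c1c(OCc2ccccc2)cc(OCc2ccccc2)c2c(=O)c(-c3ccc(OCc4ccccc4)cc3OCc3ccccc3)coc12
F5 | step 8 | racemic 3-(2,4-dihydroxyphenyl)-5,7-dihydroxy-8-(3-hydroxy-3-methylbutyl)chroman-4-one (kievitone hydrate) | CC(C)(O)CCc1c(O)cc(O)c2c1OCC(c1ccc(O)cc1O)C2=O
F6 | step 8 | racemic 3-(2,4-diacetoxyphenyl)-5,7-diacetoxy-8-(3-hydroxy-3-methylbutyl)chroman-4-one | CC(=O)Oc1ccc(C2COc3c(CCC(C)(C)O)c(OC(C)=O)cc(OC(C)=O)c3C2=O)c(OC(C)=O)c1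
F7 | step 8 | 3-(2,4-diacetoxyphenyl)-5,7-diacetoxy-8-(3-hydroxy-3-methylbutyl)-4H-chromen-4-one | CC(=O)Oc1ccc(-c2coc3c(CCC(C)(C)O)c(OC(C)=O)cc(OC(C)=O)c3c2=O)c(OC(C)=O)c1
```
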